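**Assumption:** The target has no stereocentres and is treated as achiral (no configurationally stable atropisomers assumed), so there is no enantiomer to select. The racemic C3 centre in intermediates 7 and 12 is destroyed in Step 10.

## Retrosynthetic overview

1. Pestalone H (14) ⇐ bis-MOM ether 13, with an acid-only global deprotection last.
2. 13 ⇐ aryl phthalidyl ether ("pseudo-ester") 12, by a new I/Mg-exchange-triggered anionic pseudo-ester Fries rearrangement that makes the hindered Ar–C(=O)–Ar bond and unmasks both the ring-A OH and the CHO.
3. 12 ⇐ ring-B lactol 7 + ring-A iodophenol 11 (C3–OAr bond).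
4. 7 ⇐ methyl 3,5-dihydroxybenzoate (formylation, MOM protection, bromination, Stille prenylation, hydrolysis); 11 ⇐ 3-methoxy-5-methylphenol (ortho-Cl, para-Br, then I).
5. Rings: both benzene rings are purchased. The only ring formed is the lactol/lactone of 7 (Step 5), which is opened again in Step 10.

## Route

**Step 1**
Reactants: 1, methyl 3,5-dihydroxybenzoate
Product: 2, methyl 2-formyl-3,5-dihydroxybenzoate
Conditions: POCl3, DMF, 0 °C → rt; then H2O
Reagents that add atoms: N,N-dimethylformamide, CN(C)C=O (formyl carbon); water, O (formyl oxygen on iminium hydrolysis)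
Why: Vilsmeier–Haack formylation attacks C2, which is ortho/para to the two hydroxyls, rather than the o,o-site C4 between them, as is usual for 3,5-dioxygenated benzoates.

**Step 2**
Reactants: 2, methyl 2-formyl-3,5-dihydroxybenzoate
Product: 3, methyl 2-formyl-3,5-bis(methoxymethoxy)benzoate
Conditions: NaH, MOMCl, DMF, 0 °C → rt
Reagents that add atoms: chloromethyl methyl ether, COCCl
Why: Williamson-type O-alkylation of both phenoxides (MOM protection); NaH is used because the OH hydrogen-bonded to the aldehyde alkylates poorly with amine bases, and MOM survives all later basic, Pd and organomagnesium steps.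

**Step 3**
Reactants: 3, methyl 2-formyl-3,5-bis(methoxymethoxy)benzoate
Product: 4, methyl 2-bromo-6-formyl-3,5-bis(methoxymethoxy)benzoate
Conditions: NBS, MeCN, 0 °C → rt, dark
Reagents that add atoms: N-bromosuccinimide, O=C1CCC(=O)N1Br
Why: Electrophilic aromatic bromination goes to the remaining position that is ortho to one OMOM and para to the other, not to the more hindered site between the two acetals.

**Step 4**
Reactants: 4, methyl 2-bromo-6-formyl-3,5-bis(methoxymethoxy)benzoate; 5, tributyl(3-methylbut-2-en-1-yl)stannane
Product: 6, methyl 2-formyl-3,5-bis(methoxymethoxy)-6-(3-methylbut-2-en-1-yl)benzoate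
Conditions: Pd(PPh3)4 (5 mol %), DMF, 95 °C, degassed
Reagents that add atoms: compound 5, CCCC[Sn](CCCC)(CCCC)CC=C(C)C
Why: Stille cross-coupling transfers the prenyl group with bonding at the unsubstituted terminus (linear product), and unlike a prenylboronate the stannane does not add to the free aldehyde.

**Step 5**
Reactants: 6, methyl 2-formyl-3,5-bis(methoxymethoxy)-6-(3-methylbut-2-en-1-yl)benzoate
Product: 7, (±)-3-hydroxy-4,6-bis(methoxymethoxy)-7-(3-methylbut-2-en-1-yl)isobenzofuran-1(3H)-one (cyclic lactol tautomer of the 2-formylbenzoic acid)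
Conditions: LiOH·H2O, THF/H2O, rt; acidify to pH 4 with NaH2PO4/citric acid
Reagents that add atoms: lithium hydroxide, [Li+].[OH-]; water, O (one oxygen from hydroxide/water replaces the OMe)
Why: Saponification of this 2,6-disubstituted benzoate is fast at rt because the neighbouring aldehyde hydrate delivers the oxygen intramolecularly, and the resulting 2-formylbenzoic acid closes to its lactol (new C3 centre racemic and irrelevant).

**Step 6**
Reactants: 8, 3-methoxy-5-methylphenol
Product: 9, 2-chloro-5-methoxy-3-methylphenol
Conditions: SO2Cl2 (1.0 equiv), i-Bu2NH (10 mol %), toluene, 65 °C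
Reagents that add atoms: sulfuryl chloride, O=S(=O)(Cl)Cl
Why: Amine-catalysed ortho-selective electrophilic chlorination of a phenol; of the two ortho sites, the one para to OMe (between OH and CH3) is favoured over the crowded site between the two oxygens, and the minor para-chloro isomer is removed by chromatography (regiochemistry confirmed by HMBC/NOE).

**Step 7**
Reactants: 9, 2-chloro-5-methoxy-3-methylphenol
Product: 10, 4-bromo-2-chloro-5-methoxy-3-methylphenol
Conditions: n-Bu4NBr3 (1.0 equiv), CH2Cl2/MeOH (2:1), rt
Reagents that add atoms: tetrabutylammonium tribromide, CCCC[N+](CCCC)(CCCC)CCCC.[Br-].BrBr (tribromide written as its bromide·Br2 form)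
Why: Electrophilic aromatic bromination with a para-selective phenol brominating agent puts Br para to OH (ortho to OMe); the only alternative is the less reactive site between the two oxygens.

**Step 8**
Reactants: 10, 4-bromo-2-chloro-5-methoxy-3-methylphenol
Product: 11, 4-bromo-2-chloro-6-iodo-5-methoxy-3-methylphenol
Conditions: NIS, TsOH·H2O (10 mol %), MeCN, rt
Reagents that add atoms: N-iodosuccinimide, O=C1CCC(=O)N1I
Why: Electrophilic aromatic iodination at the single remaining ring C–H, which is activated by the flanking OH and OMe.

**Step 9**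
Reactants: 7, (±)-3-hydroxy-4,6-bis(methoxymethoxy)-7-(3-methylbut-2-en-1-yl)isobenzofuran-1(3H)-one; 11, 4-bromo-2-chloro-6-iodo-5-methoxy-3-methylphenol
Product: 12, (±)-3-(4-bromo-2-chloro-6-iodo-5-methoxy-3-methylphenoxy)-4,6-bis(methoxymethoxy)-7-(3-methylbut-2-en-1-yl)isobenzofuran-1(3H)-one
Conditions: (i) 1-chloro-N,N,2-trimethylprop-1-en-1-amine (Ghosez reagent), CH2Cl2, 0 °C; (ii) 11, i-Pr2NEt, CH2Cl2, −20 °C → rt; Et3N-deactivated silica
Reagents that add atoms: none
Why: The lactol is converted under neutral conditions to the 3-chlorophthalide, whose C3 (stabilised by the ortho/para acetal oxygens) undergoes SN1-like, Koenigs–Knorr-type substitution by the acidic phenoxide, which can only O-alkylate because its ring is fully substituted.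

**Step 10**
Reactants: 12, (±)-3-(4-bromo-2-chloro-6-iodo-5-methoxy-3-methylphenoxy)-4,6-bis(methoxymethoxy)-7-(3-methylbut-2-en-1-yl)isobenzofuran-1(3H)-one
Product: 13, 2-(3-bromo-5-chloro-6-hydroxy-2-methoxy-4-methylbenzoyl)-4,6-bis(methoxymethoxy)-3-(3-methylbut-2-en-1-yl)benzaldehyde
Conditions: i-PrMgCl·LiCl (1.05 equiv), THF (0.02 M), −78 → −30 °C; AcOH/THF quench at −30 °C, then pH 5 buffer
Reagents that add atoms: none
Why: Proposed new method: an I/Mg-exchange-triggered anionic "pseudo-ester Fries" rearrangement, in which chemoselective exchange (I ≫ Br, Cl; no base, so the acidic phthalide C3–H is untouched) gives an arylmagnesium flanked by OMe and the phthalidyloxy group. Because the C3 aryloxy group sits over the lactone face, this carbanion adds to the lactone C=O through a six-membered (bicyclo[3.2.1]) transition state. The tetrahedral alkoxide then opens the lactone to a cyclic hemiacetal alkoxide, which expels the ketone-chelated magnesium phenoxide, so the diaryl ketone C–C bond, the free ring-A phenol and the aldehyde are formed in one operation and the C3 stereocentre is erased. The closest known reaction types are the anionic ortho-Fries rearrangement of O-aryl carbamates, halogen–metal-exchange-induced Fries rearrangement of o-haloaryl esters, remote anionic Fries rearrangements, and aryl-metal additions to phthalides.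

**Step 11**
Reactants: 13, 2-(3-bromo-5-chloro-6-hydroxy-2-methoxy-4-methylbenzoyl)-4,6-bis(methoxymethoxy)-3-(3-methylbut-2-en-1-yl)benzaldehyde
Product: 14, Pestalone H, 2-(3-bromo-5-chloro-6-hydroxy-2-methoxy-4-methylbenzoyl)-4,6-dihydroxy-3-(3-methylbut-2-en-1-yl)benzaldehyde
Conditions: 3 M aq HCl, MeOH/THF (1:1), 40 °C; pH 5 buffer work-up, no base, exclude light
Reagents that add atoms: none
Why: Acetal hydrolysis; both MOM ethers are ortho/para to the formyl group and cleave in dilute protic acid, well below the acidity that would cyclise the prenyl group onto the phenol, while avoiding Lewis acids keeps the ring-A OMe and avoiding base prevents the Cannizzaro–Tishchenko isomerisation of the keto-aldehyde to a phthalide.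

## Compound list

1 | methyl 3,5-dihydroxybenzoate | COC(=O)c1cc(O)cc(O)c1 | starting material
2 | methyl 2-formyl-3,5-dihydroxybenzoate | COC(=O)c1cc(O)cc(O)c1C=O | intermediate
3 | methyl 2-formyl-3,5-bis(methoxymethoxy)benzoate | COC(=O)c1cc(OCOC)cc(OCOC)c1C=O | intermediate
4 | methyl 2-bromo-6-formyl-3,5-bis(methoxymethoxy)benzoate | COC(=O)c1c(Br)c(OCOC)cc(OCOC)c1C=O | intermediate
5 | tributyl(3-methylbut-2-en-1-yl)stannane | CCCC[Sn](CCCC)(CCCC)CC=C(C)C | starting material
6 | methyl 2-formyl-3,5-bis(methoxymethoxy)-6-(3-methylbut-2-en-1-yl)benzoate | COC(=O)c1c(CC=C(C)C)c(OCOC)cc(OCOC)c1C=O | intermediate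
7 | (±)-3-hydroxy-4,6-bis(methoxymethoxy)-7-(3-methylbut-2-en-1-yl)isobenzofuran-1(3H)-one | O=C1OC(O)c2c(OCOC)cc(OCOC)c(CC=C(C)C)c12 | intermediate
8 | 3-methoxy-5-methylphenol | COc1cc(C)cc(O)c1 | starting material
9 | 2-chloro-5-methoxy-3-methylphenol | COc1cc(O)c(Cl)c(C)c1 | intermediate
10 | 4-bromo-2-chloro-5-methoxy-3-methylphenol | COc1cc(O)c(Cl)c(C)c1Br | intermediate
11 | 4-bromo-2-chloro-6-iodo-5-methoxy-3-methylphenol | COc1c(I)c(O)c(Cl)c(C)c1Br | intermediate
12 | (±)-3-(4-bromo-2-chloro-6-iodo-5-methoxy-3-methylphenoxy)-4,6-bis(methoxymethoxy)-7-(3-methylbut-2-en-1-yl)isobenzofuran-1(3H)-one | O=C1OC(Oc3c(Cl)c(C)c(Br)c(OC)c3I)c2c(OCOC)cc(OCOC)c(CC=C(C)C)c12 | intermediate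
13 | 2-(3-bromo-5-chloro-6-hydroxy-2-methoxy-4-methylbenzoyl)-4,6-bis(methoxymethoxy)-3-(3-methylbut-2-en-1-yl)benzaldehyde | COc1c(Br)c(C)c(Cl)c(O)c1C(=O)c1c(C=O)c(OCOC)cc(OCOC)c1CC=C(C)C | intermediate
14 | Pestalone H | COc1c(Br)c(C)c(Cl)c(O)c1C(=O)c1c(C=O)c(O)cc(O)c1CC=C(C)C | target

## Summary

**Total step count:** 11

**Longest linear sequence:** 8 steps (1 → 2 → 3 → 4 → 6 → 7 → 12 → 13 → 14; Steps 1–5, 9, 10, 11); the ring-A branch (8 → 11; Steps 6–8) is 3 steps.

**Three steps most likely to fail**

1. **Step 10 (proposed new rearrangement).** Risks are addition of i-PrMgCl or unrearranged arylmagnesium to the liberated aldehyde, Tishchenko-type hydride shift of the hemiacetal alkoxide to a phthalide, and simple protodeiodination.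
   Fallback (known chemistry, intermolecular): reduce 6 with NaBH4 to 4,6-bis(methoxymethoxy)-7-prenylphthalide, protect 11 as its MOM ether, and generate the aryl-metal by I/Li exchange (n-BuLi, −100 °C) or I/Mg exchange. Add it to the phthalide to give the 2-(hydroxymethyl)benzophenone, oxidise CH2OH to CHO with MnO2 or DMP, then deprotect as in Step 11.

2. **Step 9 (pseudo-ester formation).** The acetal carbon and the 2,6-dihalophenoxide are both hindered, the phenoxide could instead attack the acyl carbon to give the open aryl ester, and 12 may ionise on silica.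
   Fallback: form the C3–OAr bond by Mitsunobu redox condensation of lactol 7 with the acidic phenol 11 (PPh3, DIAD), i.e. oxyphosphonium activation of the lactol instead of halide displacement. If no pseudo-ester can be isolated, use the intermolecular route given under item 1.

3. **Step 11 (final MOM removal).** Risks are acid-promoted cyclisation of the o-prenylphenol to a chroman and isomerisation of the keto-aldehyde.
   Fallback: change the protecting-group strategy so the finished keto-aldehyde never meets protic acid. Carry the ring-B phenols as TIPS ethers from compound 2 (TIPSOTf, 2,6-lutidine), cleave the methyl ester at the lactol stage with Me3SnOH instead of LiOH, and finish with buffered fluoride desilylation (TBAF/AcOH or HF·pyridine, 0 °C).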